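Numbering: C1 = C(OH) bearing C7H2OBz, C2 = CH‑OMe, C3=C4 alkene, C5 = CH‑OBz, C6 = CH‑OAc. TBS = tert‑butyldimethylsilyl.
**Late cuts:** the three ester C–O bonds and a C1–O silyl ether come off first. C5–O and C7 are then tied back into a γ‑lactone and C6 is raised to a ketone, which gives a 6‑oxabicyclo[3.2.1]oct‑3‑ene‑7,8‑dione.
**Key cut:** C4–C5 and C1–C2 are cut together as a [3+3]. C2–C3–C4 becomes the 1,3‑dimethoxyallyl cation, which already carries the OMe. C5–C6–C1–C7 becomes 2‑hydroxytetronic acid, used as its tris(silyloxy)furan.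
**Enabling feature:** O on C5 and C7 on C1 are cis‑1,3 on the cyclohexene. The ring O–C7(=O)–C1–C6(=O)–C5 is therefore an aci‑reductone that is nucleophilic at C5 and C1, and in the bicycle C5–H is a bridgehead and C1 is quaternary.
**Forward order:** the furanone ring is made by Dieckmann closure, the carbocycle is bridged across it in one step, and the temporary lactone ring is opened by reduction. Acylation and desilylation follow.
**Stereochemistry:** C5 comes from a chiral ion‑pair catalyst, C1 from the bridge, C2 from the s‑trans (Z)‑cation (OMe pseudo‑equatorial), and C6 from hydride delivery over the lactone bridge.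

Key step: step 5

Assumption: precedent does not tell which antipode of the squaramide catalyst leads to the (5R) series. The antipode that does so is meant in step 5. Both antipodes are accessible, and the sense is fixed in a first run.

Step 1
Reactants: 1 methyl glycolate; 2 (benzyloxy)acetyl chloride
Product: 3 methyl 2-{[2-(benzyloxy)acetyl]oxy}acetate
Conditions: Et3N, DMAP (cat.), CH2Cl2, 0 °C to rt
Reagents that add atoms: none
Why: Acylation of a primary alcohol with an acid chloride under amine base is routine esterification and creates no stereocentre.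

Step 2
Reactants: 3 methyl 2-{[2-(benzyloxy)acetyl]oxy}acetate
Product: 4 3-(benzyloxy)-4-hydroxyfuran-2(5H)-one
Conditions: LiHMDS (2.2 equiv), THF, −78 °C; then 1 M HCl
Reagents that add atoms: none
Why: In this Dieckmann (intramolecular Claisen) condensation the benzyloxyacetate enolate attacks the methyl ester 5-exo-trig, and deprotonation of the acidic tetronic acid drives the closure, as is well precedented for 3-alkoxytetronic acids.

Step 3
Reactants: 4 3-(benzyloxy)-4-hydroxyfuran-2(5H)-one
Product: 5 3,4-dihydroxyfuran-2(5H)-one (2-hydroxytetronic acid)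
Conditions: H2 (1 atm), 10% Pd/C, EtOAc, rt
Reagents that add atoms: none
Why: Hydrogenolysis of the O-benzyl group leaves the tetrasubstituted push–pull enediol C=C untouched, as known for O-benzyl aci-reductones.

Step 4
Reactants: 5 3,4-dihydroxyfuran-2(5H)-one
Product: 6 2,3,4-tris(tert-butyldimethylsilyloxy)furan
Conditions: TBSOTf (3.3 equiv), Et3N (4 equiv), CH2Cl2, 0 °C; pentane extraction, used at once under argon
Reagents that add atoms: tert-butyldimethylsilyl triflate, CC(C)(C)[Si](C)(C)OS(=O)(=O)C(F)(F)F
Why: O-silylation of both enolic OH groups followed by soft enolisation (γ-deprotonation) of the butenolide with R3SiOTf/Et3N is the standard 2-silyloxyfuran synthesis and is driven by aromatisation.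

Step 5
Reactants: 6 2,3,4-tris(tert-butyldimethylsilyloxy)furan; 7 (E)-1,3,3-trimethoxyprop-1-ene
Product: 9 (1R,2S,5R)-1-(tert-butyldimethylsilyloxy)-2-methoxy-6-oxabicyclo[3.2.1]oct-3-ene-7,8-dione, via C5-dimethoxyallyl butenolide 8 (not isolated)
Conditions: chiral arylpyrrolidine squaramide hydrogen-bond donor (10 mol %), TBSOTf (10 mol %), 4 Å MS, t-BuOMe/CH2Cl2, 0.02 M, −78 to −50 °C; Et3N quench at −78 °C, pH 7 buffer
Reagents that add atoms: none
Why: Proposed new method: the squaramide-bound silyl triflate takes methoxide from 7 to give the symmetric 1,3-dimethoxyallyl cation as a chiral ion pair, the free C5 of furan 6 adds to one terminus (vinylogous Mukaiyama addition, C4–C5, giving 8), the now allylic C4–OMe ionises again to the O-methylated (Z)-enal cation, and the remaining C6 enol silane attacks C2 (C1–C2) with loss of the second silyl group as MeOTBS. The closest known reaction types are the Lewis acid [3+3] cyclocondensation of 1,3-bis(silyloxy)-1,3-dienes with malonaldehyde acetals (which ends in arenes), the C5-selective addition of 4-alkoxy-2-silyloxyfurans to acetals, and the hydrogen-bond-donor/silyl triflate co-catalysed enantioselective Mukaiyama addition to acetals. The carbocycle closes 6-(enolendo)-exo-trig across C5 and C1 of the butenolide, only the (Z)-cation can reach C1, and E/Z exchange stays open through reversible return of MeOTBS to C4. C5 is set by the chiral anion in the first, irreversible C–C bond formation, C1 follows from it because a three-atom bridge can span only one face of the five-membered ring, and C2 should carry OMe pseudo-equatorial (trans to C1–O) because the (Z)-cation reacts s-trans, with H and not OMe turned toward the C6 siloxy group. The regiochemistry needed (OMe next to C1, alkene next to C5) is secured because the nucleophile that attacks first always ends on the carbon that later loses methoxide, and the unsubstituted C5 of 6 is far more accessible than the fully substituted C1. C- rather than O-closure and survival of the strained push–pull C1–C2 bond require kinetic control (catalytic acid, low temperature, cold amine quench), while aromatisation and vinylogous loss of methanol are excluded since C1 is quaternary and C5–H sits at a bridgehead (Bredt's rule).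

Step 6
Reactants: 9 (1R,2S,5R)-1-(tert-butyldimethylsilyloxy)-2-methoxy-6-oxabicyclo[3.2.1]oct-3-ene-7,8-dione
Product: 10 (1S,2S,5R,8S)-1-(tert-butyldimethylsilyloxy)-8-hydroxy-2-methoxy-6-oxabicyclo[3.2.1]oct-3-en-7-one (8-OH syn to the C2–C4 bridge; the C1 descriptor changes only through CIP ranking)
Conditions: NaBH4, CeCl3·7H2O, MeOH/CH2Cl2, −78 °C; AcOH quench
Reagents that add atoms: none
Why: Luche-type 1,2-reduction takes the strained bridge ketone and not the lactone, and hydride should arrive over the flat, hydrogen-free O6–C7(=O) bridge rather than over the C2–C4 bridge with its pseudo-axial C2–H, which sets C6 of the target with OH cis to C1–O.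

Step 7
Reactants: 10 (1S,2S,5R,8S)-1-(tert-butyldimethylsilyloxy)-8-hydroxy-2-methoxy-6-oxabicyclo[3.2.1]oct-3-en-7-one
Product: 11 (1S,2S,5R,6S)-1-(tert-butyldimethylsilyloxy)-1-(hydroxymethyl)-2-methoxycyclohex-3-ene-5,6-diol (target numbering)
Conditions: DIBAL-H (5 equiv), CH2Cl2, −78 to 0 °C; aq. Rochelle salt
Reagents that add atoms: none
Why: Hydride reduction of the lactone to the diol removes the temporary ring and frees exactly the two oxygens (C5–OH, C7–OH) that become benzoates, while covalent aluminium alkoxides in CH2Cl2 keep silyl migration down and no stereocentre is touched.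

Step 8
Reactants: 11 (1S,2S,5R,6S)-1-(tert-butyldimethylsilyloxy)-1-(hydroxymethyl)-2-methoxycyclohex-3-ene-5,6-diol
Product: 12 [(1S,2S,5R,6S)-5-(benzoyloxy)-1-(tert-butyldimethylsilyloxy)-6-hydroxy-2-methoxycyclohex-3-en-1-yl]methyl benzoate
Conditions: BzCl (2.2 equiv), pyridine, CH2Cl2, −40 to 0 °C
Reagents that add atoms: benzoyl chloride, O=C(Cl)c1ccccc1
Why: In this site-selective acylation the primary C7–OH and the allylic C5–OH should react first, because C6–OH is flanked by the quaternary C1 carrying the bulky OTBS group.

Step 9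
Reactants: 12 [(1S,2S,5R,6S)-5-(benzoyloxy)-1-(tert-butyldimethylsilyloxy)-6-hydroxy-2-methoxycyclohex-3-en-1-yl]methyl benzoate
Product: 13 [(1R,2S,5R,6S)-6-acetoxy-5-(benzoyloxy)-1-(tert-butyldimethylsilyloxy)-2-methoxycyclohex-3-en-1-yl]methyl benzoate
Conditions: Ac2O, Et3N, DMAP (cat.), CH2Cl2, rt
Reagents that add atoms: acetic anhydride, CC(=O)OC(C)=O
Why: DMAP-catalysed acetylation of the only free (secondary) hydroxyl is routine even next to a hindered centre, because the acyl group is small.

Step 10
Reactants: 13 [(1R,2S,5R,6S)-6-acetoxy-5-(benzoyloxy)-1-(tert-butyldimethylsilyloxy)-2-methoxycyclohex-3-en-1-yl]methyl benzoate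
Product: 14 [(1R,2S,5R,6S)-6-acetoxy-5-(benzoyloxy)-1-hydroxy-2-methoxycyclohex-3-en-1-yl]methyl benzoate (target)
Conditions: HF·pyridine, THF/pyridine, 0 °C to rt
Reagents that add atoms: none
Why: Fluoride-mediated desilylation in a buffered acidic medium frees the tertiary alcohol without the base-induced acyl migration that TBAF could cause, and the esters, the allylic ether and the alkene are inert.

Compound list
1 | methyl glycolate | COC(=O)CO | starting material
2 | (benzyloxy)acetyl chloride | O=C(Cl)COCc1ccccc1 | starting material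
3 | methyl 2-{[2-(benzyloxy)acetyl]oxy}acetate | COC(=O)COC(=O)COCc1ccccc1 | intermediate
4 | 3-(benzyloxy)-4-hydroxyfuran-2(5H)-one | O=C1OCC(O)=C1OCc1ccccc1 | intermediate
5 | 3,4-dihydroxyfuran-2(5H)-one (2-hydroxytetronic acid) | O=C1OCC(O)=C1O | intermediate
6 | 2,3,4-tris(tert-butyldimethylsilyloxy)furan | CC(C)(C)[Si](C)(C)Oc1coc(O[Si](C)(C)C(C)(C)C)c1O[Si](C)(C)C(C)(C)C | intermediate
7 | (E)-1,3,3-trimethoxyprop-1-ene | CO/C=C/C(OC)OC | starting material
8 | (5R)-5-[(2E)-1,3-dimethoxyprop-2-en-1-yl]-3,4-bis(tert-butyldimethylsilyloxy)furan-2(5H)-one (both epimers at the side-chain carbinol carbon, which is lost later) | CO/C=C/C(OC)[C@H]1OC(=O)C(O[Si](C)(C)C(C)(C)C)=C1O[Si](C)(C)C(C)(C)C | intermediate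
9 | (1R,2S,5R)-1-(tert-butyldimethylsilyloxy)-2-methoxy-6-oxabicyclo[3.2.1]oct-3-ene-7,8-dione | CO[C@H]1C=C[C@@H](OC2=O)C(=O)[C@]12O[Si](C)(C)C(C)(C)C | intermediate
10 | (1S,2S,5R,8S)-1-(tert-butyldimethylsilyloxy)-8-hydroxy-2-methoxy-6-oxabicyclo[3.2.1]oct-3-en-7-one | CO[C@H]1C=C[C@@H](OC2=O)[C@H](O)[C@]12O[Si](C)(C)C(C)(C)C | intermediate
11 | (1S,2S,5R,6S)-1-(tert-butyldimethylsilyloxy)-1-(hydroxymethyl)-2-methoxycyclohex-3-ene-5,6-diol | CO[C@H]1C=C[C@@H](O)[C@H](O)[C@@]1(O[Si](C)(C)C(C)(C)C)CO | intermediate
12 | [(1S,2S,5R,6S)-5-(benzoyloxy)-1-(tert-butyldimethylsilyloxy)-6-hydroxy-2-methoxycyclohex-3-en-1-yl]methyl benzoate | CO[C@H]1C=C[C@@H](OC(=O)c2ccccc2)[C@H](O)[C@@]1(O[Si](C)(C)C(C)(C)C)COC(=O)c1ccccc1 | intermediate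
13 | [(1R,2S,5R,6S)-6-acetoxy-5-(benzoyloxy)-1-(tert-butyldimethylsilyloxy)-2-methoxycyclohex-3-en-1-yl]methyl benzoate | CO[C@H]1C=C[C@@H](OC(=O)c2ccccc2)[C@H](OC(C)=O)[C@@]1(O[Si](C)(C)C(C)(C)C)COC(=O)c1ccccc1 | intermediate
14 | [(1R,2S,5R,6S)-6-acetoxy-5-(benzoyloxy)-1-hydroxy-2-methoxycyclohex-3-en-1-yl]methyl benzoate | CO[C@H]1C=C[C@@H](OC(=O)c2ccccc2)[C@H](OC(C)=O)[C@@]1(O)COC(=O)c1ccccc1 | target

Total step count: 10. Longest linear sequence: 10 steps (1 to 14).

Steps most likely to fail

**Step 5.**
- What may go wrong: the second closure may stall or run through the enol oxygen. The strained C1–C2 bond may re-ionise under the acid. Ion-pair control over the furan face may be poor.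
- Scope of the fallback: it sets out from 5 and comes back at 11. It makes the two bonds separately with known reaction types and takes the absolute configuration from a resolution.
- Protection and C1–C2: compound 5 is bis-silylated (TBSCl, imidazole, DMF) to 3,4-bis(tert-butyldimethylsilyloxy)furan-2(5H)-one F1. Its enol silane adds to propynal dimethyl acetal at C1 (TMSOTf, CH2Cl2, −78 °C, Mukaiyama-type acetal aldol) to give racemic 3-(1-methoxyprop-2-yn-1-yl)-3-(tert-butyldimethylsilyloxy)furan-2,4(3H,5H)-dione F2.
- C4–C5: TBSOTf/Et3N converts F2 into the C5=C6 enol silane 3-(1-methoxyprop-2-yn-1-yl)-3,4-bis(tert-butyldimethylsilyloxy)furan-2(3H)-one F3. A cationic phosphine–gold(I) catalyst in CH2Cl2/MeOH closes C4–C5 by the known 6-endo-dig carbocyclisation of enol silanes onto alkynes. This gives (±)-9, and the C2 epimer is removed by chromatography.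
- Resolution and return: the conditions of step 6 give (±)-10, which is esterified with (S)-O-methylmandelic acid (DCC, DMAP). The diastereomers are separated, and the (S)-O-methylmandelate of 10 F4 is treated as in step 7. DIBAL-H cleaves the ester and the lactone together to give 11.

**Step 8.**
- What may go wrong: site selectivity between C5–OH and C6–OH may be poor, or benzoyl may migrate from O5 to O6.
- Scope of the fallback: it sets out from 11 and comes back at 12. It replaces kinetic selectivity by protecting-group differentiation.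
- Sequence: 2-methoxypropene/PPTS bridges the only 1,3-diol (the C5/C6 diol is trans) to give the 6,7-O-isopropylidene acetal of 11 F5. BzCl/DMAP then gives its C5 benzoate F6, and 80% AcOH gives the C5-monobenzoate 6,7-diol F7.
- Return: BzCl (1.05 equiv), collidine, −40 °C acylates the primary hydroxyl in preference to the hindered secondary one and gives 12.

**Step 6.**
- What may go wrong: hydride may attack over the alkene bridge (wrong facial selectivity at C6), or the β-keto lactone may undergo retro-Claisen opening in the alcoholic medium.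
- Scope of the fallback: it sets out from 9 and comes back at 10. It replaces substrate control by catalyst control under aprotic conditions.
- Sequence: a CBS reduction with (R)-Me-CBS and BH3·SMe2 in toluene at −40 °C is used. The catalyst distinguishes the quaternary C1 (large) from the C5 methine (small) and should deliver the (8S) alcohol.

Further compounds
F1 | step 5 | 3,4-bis(tert-butyldimethylsilyloxy)furan-2(5H)-one | O=C1OCC(O[Si](C)(C)C(C)(C)C)=C1O[Si](C)(C)C(C)(C)C
F2 | step 5 | 3-(1-methoxyprop-2-yn-1-yl)-3-(tert-butyldimethylsilyloxy)furan-2,4(3H,5H)-dione (racemic, relative configuration shown) | CO[C@@H](C#C)[C@@]1(O[Si](C)(C)C(C)(C)C)C(=O)COC1=O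
F3 | step 5 | 3-(1-methoxyprop-2-yn-1-yl)-3,4-bis(tert-butyldimethylsilyloxy)furan-2(3H)-one (racemic, relative configuration shown) | CO[C@@H](C#C)[C@@]1(O[Si](C)(C)C(C)(C)C)C(O[Si](C)(C)C(C)(C)C)=COC1=O
F4 | step 5 | (S)-O-methylmandelate of 10 | CO[C@H]1C=C[C@@H](OC2=O)[C@H](OC(=O)[C@@H](OC)c3ccccc3)[C@]12O[Si](C)(C)C(C)(C)C
F5 | step 8 | 6,7-O-isopropylidene acetal of 11 | CO[C@H]1C=C[C@@H](O)[C@H](OC(C)(C)OC2)[C@]12O[Si](C)(C)C(C)(C)C
F6 | step 8 | C5 benzoate of the 6,7-O-isopropylidene acetal | CO[C@H]1C=C[C@@H](OC(=O)c3ccccc3)[C@H](OC(C)(C)OC2)[C@]12O[Si](C)(C)C(C)(C)C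
F7 | step 8 | C5-monobenzoate 6,7-diol | CO[C@H]1C=C[C@@H](OC(=O)c2ccccc2)[C@H](O)[C@@]1(O[Si](C)(C)C(C)(C)C)CO
F0 | step 6 | none | none
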